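**Retrosynthetic overview**

1. Violacene is numbered as (1R,2S,4R,5R)-1-(bromomethyl)-1,2,4-trichloro-5-[(E)-2-chloroethenyl]-5-methylcyclohexane. The carbocycle is closed last, at C5–C6, by a biomimetic chloronium-triggered, chloride-terminated cation–olefin cyclisation of the acyclic ocimene-type triene 14. Triene 14 carries only the C2 stereocentre and gains the ring, two chlorines and the C1, C4 and C5 stereocentres in that step.
2. Enabling feature: C5 (quaternary, methyl/chlorovinyl, next to C4–Cl) is the tertiary end of a chloroallyl cation formed by Cl+ addition to a (Z)-1-chloro-3-methyl-1,3-diene. C6H2–C1(Cl)–CH2Br is a 2-(bromomethyl)alkene that has taken up that cation at its CH2 end and chloride at its substituted carbon through a bromiranium ion.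
3. 14 ⇐ silyl ether 13 (OTBS → Br) ⇐ (6R)-alcohol 12 (OH → Cl with inversion) ⇐ Takai chloro-olefination of lactol 10.
4. The (3Z)-alkene is fixed by a temporary ring: α-methyl-dihydropyranone 9 from ring-closing metathesis of methacrylate 8, opened again at the lactol stage.
5. The single stereocentre is set by catalysis (Keck allylation of acrolein 4, two steps from diol 1). Ring order: lactone ring (step 5, opened in step 7), then the cyclohexane ring (step 10).

Key step: step 10

Remark: in steps 7–10 the chain of 11–15 is numbered C1 (CHCl or CHO) to C8 (=CH2) with the CH2X branch on C7; chain atoms C3, C4, C5, C6, C7, C8 become ring atoms C5, C4, C3, C2, C1, C6. The Keck allylation of the 2-substituted acrolein 4 is assumed to follow its usual facial sense ((R)-ligand, Re face).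

**Route**

Step 1
Reactants: 1 2-methylidenepropane-1,3-diol
Product: 3 2-({[tert-butyl(dimethyl)silyl]oxy}methyl)prop-2-en-1-ol, via monosodium alkoxide 2 (not isolated)
Conditions: NaH (1.0 equiv), THF, 0 °C to rt; then TBSCl (1.0 equiv), rt
Reagents that add atoms: tert-butyldimethylsilyl chloride, CC(C)(C)[Si](C)(C)Cl
Why: O-silylation of the sparingly soluble monosodium alkoxide should give clean mono-protection of the symmetric diol; no stereocentre is formed.

Step 2
Reactants: 3 2-({[tert-butyl(dimethyl)silyl]oxy}methyl)prop-2-en-1-ol
Product: 4 2-({[tert-butyl(dimethyl)silyl]oxy}methyl)prop-2-enal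
Conditions: MnO2 (10 equiv), CH2Cl2, rt
Reagents that add atoms: none
Why: MnO2 oxidation of a primary allylic alcohol should stop at the 2-substituted acrolein and leave the silyl ether untouched; no stereocentre is formed.

Step 3
Reactants: 4 2-({[tert-butyl(dimethyl)silyl]oxy}methyl)prop-2-enal; 5 allyltributylstannane
Product: 6 (3R)-2-({[tert-butyl(dimethyl)silyl]oxy}methyl)hexa-1,5-dien-3-ol
Conditions: (R)-BINOL (20 mol %), Ti(OiPr)4 (10 mol %), 4 Å MS, CH2Cl2, −20 °C; aq. NaHCO3
Reagents that add atoms: none
Why: Keck asymmetric allylation, in which the BINOL–Ti(OiPr)4 Lewis acid activates the enal and the (R)-ligand should direct the allylstannane to the Re face, setting C3 as (R), the only stereocentre in the route that is made by a catalyst.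

Step 4
Reactants: 6 (3R)-2-({[tert-butyl(dimethyl)silyl]oxy}methyl)hexa-1,5-dien-3-ol; 7 methacryloyl chloride
Product: 8 (3R)-2-({[tert-butyl(dimethyl)silyl]oxy}methyl)hexa-1,5-dien-3-yl 2-methylprop-2-enoate
Conditions: Et3N (2 equiv), DMAP (10 mol %), CH2Cl2, 0 °C to rt
Reagents that add atoms: none
Why: DMAP-catalysed acylation of the secondary allylic alcohol with an acid chloride, which does not touch the stereocentre.

Step 5
Reactants: 8 (3R)-2-({[tert-butyl(dimethyl)silyl]oxy}methyl)hexa-1,5-dien-3-yl 2-methylprop-2-enoate
Product: 9 (6R)-6-(3-{[tert-butyl(dimethyl)silyl]oxy}prop-1-en-2-yl)-3-methyl-5,6-dihydro-2H-pyran-2-one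
Conditions: second-generation Grubbs catalyst (H2IMes)(PCy3)Cl2Ru=CHPh (5 mol %), CH2Cl2 (0.005 M), 40 °C
Reagents that add atoms: none
Why: ring-closing metathesis of an allyl/methacrylate diene to an α-methyl-α,β-unsaturated δ-lactone is well precedented, the six-membered ring forces the new trisubstituted alkene to be (Z), and the 1,1-disubstituted alkene next to the carbinol carbon could only close a four-membered ring or a tetrasubstituted butenolide and should stay a bystander.

Step 6
Reactants: 9 (6R)-6-(3-{[tert-butyl(dimethyl)silyl]oxy}prop-1-en-2-yl)-3-methyl-5,6-dihydro-2H-pyran-2-one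
Product: 10 (6R)-6-(3-{[tert-butyl(dimethyl)silyl]oxy}prop-1-en-2-yl)-3-methyl-5,6-dihydro-2H-pyran-2-ol (anomer mixture)
Conditions: iBu2AlH (1.1 equiv), CH2Cl2, −78 °C; aq. potassium sodium tartrate
Reagents that add atoms: none
Why: low-temperature DIBAL-H 1,2-reduction of a lactone stops at the tetrahedral aluminium hemiacetal and should give the lactol on work-up; the anomeric centre forms as a mixture of no consequence.

Step 7
Reactants: 10 (6R)-6-(3-{[tert-butyl(dimethyl)silyl]oxy}prop-1-en-2-yl)-3-methyl-5,6-dihydro-2H-pyran-2-ol
Product: 12 (1E,3Z,6R)-7-({[tert-butyl(dimethyl)silyl]oxy}methyl)-1-chloro-3-methylocta-1,3,7-trien-6-ol, via open-chain hydroxy enal 11 (not isolated)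
Conditions: CrCl2 (8 equiv), CHCl3 (3 equiv), THF, 65 °C
Reagents that add atoms: chloroform, ClC(Cl)Cl
Why: Takai chloro-olefination of the open-chain aldehyde tautomer should give the (E)-chloroalkene by anti elimination from the gem-dichromium adduct, tolerates the free hydroxyl group, the silyl ether and both alkenes, and keeps the ring-derived (3Z) geometry.

Step 8
Reactants: 12 (1E,3Z,6R)-7-({[tert-butyl(dimethyl)silyl]oxy}methyl)-1-chloro-3-methylocta-1,3,7-trien-6-ol
Product: 13 (1E,3Z,6S)-7-({[tert-butyl(dimethyl)silyl]oxy}methyl)-1,6-dichloro-3-methylocta-1,3,7-triene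
Conditions: PPh3 (1.3 equiv), hexachloroacetone (3 equiv), CH2Cl2, 0 °C
Reagents that add atoms: hexachloroacetone, ClC(Cl)(Cl)C(=O)C(Cl)(Cl)Cl
Why: Appel-type deoxychlorination with PPh3/hexachloroacetone is the standard way to turn secondary allylic alcohols into chlorides by SN2 displacement with inversion [(6R)-OH to (6S)-Cl] and with little allylic transposition, because the phosphonium–chloride ion pair collapses at carbon before it can dissociate.

Step 9
Reactants: 13 (1E,3Z,6S)-7-({[tert-butyl(dimethyl)silyl]oxy}methyl)-1,6-dichloro-3-methylocta-1,3,7-triene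
Product: 14 (1E,3Z,6S)-7-(bromomethyl)-1,6-dichloro-3-methylocta-1,3,7-triene
Conditions: Ph3PBr2 (1.3 equiv), CH2Cl2, 0 °C to rt; used at once
Reagents that add atoms: triphenylphosphine dibromide, BrP(Br)(c1ccccc1)(c1ccccc1)c1ccccc1
Why: Ph3PBr2 converts primary silyl ethers directly into bromides (silyl transfer to bromide, then displacement of Ph3PO at the primary allylic carbon), SN2 and SN2' attack give the same constitution because the allyl unit is symmetrical about C7, and the C6 stereocentre is not involved.

Step 10
Reactants: 14 (1E,3Z,6S)-7-(bromomethyl)-1,6-dichloro-3-methylocta-1,3,7-triene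
Product: 17 violacene [(1R,2S,4R,5R)-1-(bromomethyl)-1,2,4-trichloro-5-[(E)-2-chloroethenyl]-5-methylcyclohexane], via chloroallyl cation 15 (not isolated), via spiro bromiranium ion 16 (not isolated)
Conditions: [Et2SCl][SbCl6] (1.05 equiv), MeNO2–CH2Cl2 (1:1), −30 °C; aq. NaHCO3/Na2S2O3
Reagents that add atoms: chlorodiethylsulfonium hexachloroantimonate, CC[S+](Cl)CC.Cl[Sb-](Cl)(Cl)(Cl)(Cl)Cl
Why: Proposed new method: Cl+ is transferred from the chlorosulfonium ion to C4 of the (3Z)-1-chlorodiene (the most electron-rich π-system of 14, since the C7=C8 alkene carries two allylic halogens) to give the chlorine-stabilised allyl cation 15, whose tertiary end C3 is attacked by C8 while bromine of the CH2Br group bridges C7, and hexachloroantimonate then opens bromiranium ion 16 at its tertiary carbon; the closest known reaction type is the chloronium-initiated cation–olefin (polyene) cyclisation with halosulfonium hexachloroantimonate reagents, extended here to a chlorodiene initiator, an allylic-halide terminator and capture by chloride, the sequence assumed for the biogenesis of the cyclic Plocamium monoterpenes. The ring closes in a 6-endo-trig mode at the C7=C8 alkene (both of its carbons become ring atoms), the only closure that leaves the charge on a tertiary carbon. Ring C4 and C5 arise by anti addition of Cl and C8 across the ring-derived (Z)-alkene in a chair transition state, which places the new C–Cl bond equatorial and the chlorovinyl group axial, and the existing stereocentre (C6 of 14, ring C2) keeps its chlorine equatorial and in the plane of the attacking alkene, so that it selects the diene face and gives the 2,4-cis relationship. Ring C1 is set by double inversion, bromine bridging anti to the new C5–C6 bond and chloride entering anti to bromine, which puts Cl axial and cis to the C2 chlorine and leaves CH2Br equatorial. The step needs initiation at the diene and not at C7=C8, ring closure faster than chloride capture, proton loss or C3–C4 rotation in 15, and opening of 16 at the tertiary carbon; the doubly deactivated terminator, the non-nucleophilic counter-ion at low temperature, anchimeric assistance by bromine and the tertiary cation-stabilising centre are what should secure them.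

**Compound list**

1 | 2-methylidenepropane-1,3-diol | C=C(CO)CO | starting material
2 | monosodium alkoxide of 1 (formed in the flask) | C=C(CO)C[O-].[Na+] | intermediate
3 | 2-({[tert-butyl(dimethyl)silyl]oxy}methyl)prop-2-en-1-ol | C=C(CO)CO[Si](C)(C)C(C)(C)C | intermediate
4 | 2-({[tert-butyl(dimethyl)silyl]oxy}methyl)prop-2-enal | C=C(C=O)CO[Si](C)(C)C(C)(C)C | intermediate
5 | allyltributylstannane | C=CC[Sn](CCCC)(CCCC)CCCC | starting material
6 | (3R)-2-({[tert-butyl(dimethyl)silyl]oxy}methyl)hexa-1,5-dien-3-ol | C=CC[C@@H](O)C(=C)CO[Si](C)(C)C(C)(C)C | intermediate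
7 | methacryloyl chloride | CC(=C)C(=O)Cl | starting material
8 | (3R)-2-({[tert-butyl(dimethyl)silyl]oxy}methyl)hexa-1,5-dien-3-yl 2-methylprop-2-enoate | C=CC[C@@H](OC(=O)C(C)=C)C(=C)CO[Si](C)(C)C(C)(C)C | intermediate
9 | (6R)-6-(3-{[tert-butyl(dimethyl)silyl]oxy}prop-1-en-2-yl)-3-methyl-5,6-dihydro-2H-pyran-2-one | CC1=CC[C@H](C(=C)CO[Si](C)(C)C(C)(C)C)OC1=O | intermediate
10 | (6R)-6-(3-{[tert-butyl(dimethyl)silyl]oxy}prop-1-en-2-yl)-3-methyl-5,6-dihydro-2H-pyran-2-ol (anomer mixture) | CC1=CC[C@H](C(=C)CO[Si](C)(C)C(C)(C)C)OC1O | intermediate
11 | (2Z,5R)-6-({[tert-butyl(dimethyl)silyl]oxy}methyl)-5-hydroxy-2-methylhepta-2,6-dienal (open-chain tautomer of 10, formed in the flask) | O=C/C(C)=C\C[C@@H](O)C(=C)CO[Si](C)(C)C(C)(C)C | intermediate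
12 | (1E,3Z,6R)-7-({[tert-butyl(dimethyl)silyl]oxy}methyl)-1-chloro-3-methylocta-1,3,7-trien-6-ol | Cl/C=C/C(C)=C\C[C@@H](O)C(=C)CO[Si](C)(C)C(C)(C)C | intermediate
13 | (1E,3Z,6S)-7-({[tert-butyl(dimethyl)silyl]oxy}methyl)-1,6-dichloro-3-methylocta-1,3,7-triene | Cl/C=C/C(C)=C\C[C@H](Cl)C(=C)CO[Si](C)(C)C(C)(C)C | intermediate
14 | (1E,3Z,6S)-7-(bromomethyl)-1,6-dichloro-3-methylocta-1,3,7-triene | Cl/C=C/C(C)=C\C[C@H](Cl)C(=C)CBr | intermediate
15 | (1E,4R,6S)-7-(bromomethyl)-1,4,6-trichloro-3-methylocta-1,7-dien-3-ylium, the chloroallyl cation (formed in the flask) | Cl/C=C/[C+](C)[C@H](Cl)C[C@H](Cl)C(=C)CBr | intermediate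
16 | spiro bromiranium ion: violacene skeleton with Br+ bridging ring C1 and the exocyclic CH2, bromine on the equatorial side (formed in the flask) | C[C@]1(/C=C/Cl)C[C@@]2(C[Br+]2)[C@@H](Cl)C[C@H]1Cl | intermediate
17 | violacene, (1R,2S,4R,5R)-1-(bromomethyl)-1,2,4-trichloro-5-[(E)-2-chloroethenyl]-5-methylcyclohexane | C[C@]1(/C=C/Cl)C[C@](Cl)(CBr)[C@@H](Cl)C[C@H]1Cl | target

**Step count and risks**

Total step count: 10. Longest linear sequence: 10 steps (1 to 17).

Risk 1, step 10 (proposed new method). Ring closure onto the electron-poor C7=C8 alkene may be outrun by chloride capture of cation 15, by proton loss from C5 or the C3 methyl group, or by rotation about C3–C4 (loss of the C5 configuration). The SbCl5 that is released may also ionise the allylic C6–Cl bond and erode the controlling stereocentre. The fallback sets out from 14 and comes back at 17, and it separates chlorination from ring closure. Triene 14 would be treated with Et4NCl3 in CH2Cl2 at −78 °C, a known diene dichlorination, to give the 3,4-dichloride (1E,6S)-7-(bromomethyl)-1,3,4,6-tetrachloro-3-methylocta-1,7-diene F1 together with its allylic 1,4-isomer (6S)-7-(bromomethyl)-1,1,4,6-tetrachloro-3-methylocta-2,7-diene F2. Both are covalent reservoirs of the same cation. The unseparated mixture would then be ionised with SnCl4 in CH2Cl2 at −78 °C, a known Lewis-acid-promoted cation–olefin cyclisation of allylic chlorides with chloride return from the chlorostannate. Reversible re-ionisation should funnel the material through the irreversible C–C bond formation to 17, with no free Cl+ present during ring closure.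

Risk 2, step 7. Under the hot, Lewis-acidic chromium conditions the (Z)-enal 11 may isomerise to the (E)-enal, or lactol 10 may dehydrate to a 2H-pyran, before olefination occurs. The fallback sets out from 10 and comes back at 12, and it homologates instead of olefinating. Ohira–Bestmann reaction of the lactol (dimethyl (1-diazo-2-oxopropyl)phosphonate, K2CO3, MeOH, 0 °C to rt) would give the enyne alcohol (3R,5Z)-2-({[tert-butyl(dimethyl)silyl]oxy}methyl)-6-methylocta-1,5-dien-7-yn-3-ol F3. Hydrozirconation of the terminal alkyne with Cp2Zr(H)Cl (2.2 equiv, the first equivalent being consumed by the hydroxyl group) in THF and quenching of the alkenylzirconium species with N-chlorosuccinimide should then give the (E)-chloroalkene 12 with retention.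

Risk 3, step 9. During the direct silyl ether to bromide exchange, bromide may attack the secondary allylic chloride (allylic transposition or halide exchange with loss of configuration at C6), or adventitious HBr may add to the diene. The fallback sets out from 13 and comes back at 14, and it separates deprotection from activation. The silyl ether would be cleaved with HF·pyridine in THF/pyridine at 0 °C to the allylic alcohol (3S,5Z,7E)-3,8-dichloro-6-methyl-2-methylideneocta-5,7-dien-1-ol F4. This would be brominated under Appel conditions (CBr4, PPh3, CH2Cl2, −20 °C), which keep free bromide and acid low and should give 14.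

Further compounds
F1 | step 10 | (1E,6S)-7-(bromomethyl)-1,3,4,6-tetrachloro-3-methylocta-1,7-diene (anti adduct, both C3/C4 diastereomers) | Cl/C=C/C(C)(Cl)C(Cl)C[C@H](Cl)C(=C)CBr
F2 | step 10 | (6S)-7-(bromomethyl)-1,1,4,6-tetrachloro-3-methylocta-2,7-diene (alkene and C4 isomers) | ClC(Cl)C=C(C)C(Cl)C[C@H](Cl)C(=C)CBr
F3 | step 7 | (3R,5Z)-2-({[tert-butyl(dimethyl)silyl]oxy}methyl)-6-methylocta-1,5-dien-7-yn-3-ol | C#C/C(C)=C\C[C@@H](O)C(=C)CO[Si](C)(C)C(C)(C)C
F4 | step 9 | (3S,5Z,7E)-3,8-dichloro-6-methyl-2-methylideneocta-5,7-dien-1-ol | Cl/C=C/C(C)=C\C[C@H](Cl)C(=C)CO
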